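**Retrosynthetic overview**

1. Target 17 comes from 15 by removal of one MOM ether and six aryl silyl ethers; 15 already has the full skeleton and all three stereocentres.
2. 15 is cut at both C–C bonds of C4: C4–C4a (this bond closes pyran ring C onto ring A) and C4–C2 of stilbene ring D. Both go back to one aldehyde carbon, giving open-chain aldehyde 11 and persilylated piceatannol 13.
3. Enabling feature: C4 is a doubly benzylic CH between two resorcinol-type rings (C4a of ring A is para to O-7 and ortho to O-1; the attached carbon of ring D is ortho and para to its two oxygens). The C3 oxygen next to it is axial in the 2,3-cis ring, so it steers the second arylation trans.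
4. 11 comes from syn alcohol 7 by O-arylation at oxygen with iodide 9 (retention at C2) and cleavage of the vinyl group. 7 comes from aldehyde 2 and allyl ether 4 by Brown (Z)-alkoxyallylboration, which sets C2 and C3 together.
5. Ring order: rings A, B, D and E are bought as arenes; ring C is the only ring made and is closed last, in step 8.

Key step: step 8

Assumption: the alkoxyallylborane made from (−)-B-methoxydiisopinocampheylborane is taken to attack the same aldehyde face as its parent allyl reagent does with aryl aldehydes, which leads to the (1R,2R) alcohol 7.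

**Route**

Step 1
Reactants: 1 4-hydroxybenzaldehyde
Product: 2 4-(triisopropylsilyloxy)benzaldehyde
Conditions: TIPSCl, imidazole, DMF, rt
Reagents that add atoms: chlorotriisopropylsilane, CC(C)[Si](Cl)(C(C)C)C(C)C
Why: Imidazole-promoted silylation of the phenol gives a bulky aryl silyl ether that should survive the later base, oxidant and Lewis acid and leave with fluoride at the end.

Step 2
Reactants: 3 allyl alcohol
Product: 4 allyl methoxymethyl ether
Conditions: MOMCl, iPr2NEt, CH2Cl2, 0 °C to rt
Reagents that add atoms: chloromethyl methyl ether, COCCl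
Why: O-alkylation of the alcohol with MOMCl (acetal protection) gives the allyl ether that the alkoxyallylboration needs.

Step 3
Reactants: 2 4-(triisopropylsilyloxy)benzaldehyde; 4 allyl methoxymethyl ether
Product: 7 (1R,2R)-2-(methoxymethoxy)-1-[4-(triisopropylsilyloxy)phenyl]but-3-en-1-ol, via (Z)-3-(methoxymethoxy)allyllithium 5 (not isolated), via [(Z)-3-(methoxymethoxy)allyl]diisopinocampheylborane 6 (not isolated)
Conditions: 4, sec-BuLi, THF, −78 °C; (−)-B-methoxydiisopinocampheylborane; BF3·OEt2; then 2, −78 °C; ethanolamine work-up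
Reagents that add atoms: none
Why: Brown asymmetric alkoxyallylboration, in which the chelated Z-anion 5 gives the (Z)-γ-alkoxyallylborane 6 and this adds to 2 through a chair six-membered transition state, so that the Z geometry becomes the syn relationship and the isopinocampheyl groups choose the aldehyde face, setting both carbinol centres (the future C2 and C3) as (1R,2R).

Step 4
Reactants: 8 3-iodophenol
Product: 9 (3-iodophenoxy)triisopropylsilane
Conditions: TIPSCl, imidazole, DMF, rt
Reagents that add atoms: chlorotriisopropylsilane, CC(C)[Si](Cl)(C(C)C)C(C)C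
Why: Silylation of the phenol gives the ring A donor in a form whose bulky silyloxy group later directs the ring closure para to itself.

Step 5
Reactants: 7 (1R,2R)-2-(methoxymethoxy)-1-[4-(triisopropylsilyloxy)phenyl]but-3-en-1-ol; 9 (3-iodophenoxy)triisopropylsilane
Product: 10 triisopropyl[3-({(1R,2R)-2-(methoxymethoxy)-1-[4-(triisopropylsilyloxy)phenyl]but-3-en-1-yl}oxy)phenoxy]silane
Conditions: 9 (2 equiv), CuI (20 mol%), 3,4,7,8-tetramethyl-1,10-phenanthroline (40 mol%), Cs2CO3, 4 Å MS, toluene, 100 °C
Reagents that add atoms: none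
Why: Ullmann-type CuI-catalysed C–O coupling of a secondary alcohol with an aryl iodide forms the aryl–O bond at oxygen, so the benzylic C–O bond is never broken and the (1R) centre is kept with retention, which avoids ionisation at this p-oxybenzylic carbon.

Step 6
Reactants: 10 triisopropyl[3-({(1R,2R)-2-(methoxymethoxy)-1-[4-(triisopropylsilyloxy)phenyl]but-3-en-1-yl}oxy)phenoxy]silane
Product: 11 (2S,3R)-2-(methoxymethoxy)-3-[3-(triisopropylsilyloxy)phenoxy]-3-[4-(triisopropylsilyloxy)phenyl]propanal
Conditions: OsO4 (2 mol%), NaIO4, 2,6-lutidine, dioxane–H2O (3:1), rt; used crude at once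
Reagents that add atoms: osmium tetroxide, O=[Os](=O)(=O)=O; sodium periodate, [Na+].[O-]I(=O)(=O)=O
Why: Lemieux–Johnson oxidative cleavage (catalytic dihydroxylation, then periodate glycol cleavage) acts on the only alkene, and the lutidine buffer should keep the α-alkoxy-β-aryloxy aldehyde from epimerising or losing aryloxide (the descriptor changes to 2S only because the CHO group now outranks its neighbour).

Step 7
Reactants: 12 (E)-piceatannol
Product: 13 (E)-3,3',4',5-tetrakis(tert-butyldimethylsilyloxy)stilbene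
Conditions: TBSCl (5 equiv), imidazole, DMF, rt
Reagents that add atoms: tert-butylchlorodimethylsilane, CC(C)(C)[Si](C)(C)Cl
Why: Exhaustive silylation of the four phenols gives a CH2Cl2-soluble, Lewis-acid-stable nucleophile whose position between the two silyloxy groups is shielded.

Step 8
Reactants: 11 (2S,3R)-2-(methoxymethoxy)-3-[3-(triisopropylsilyloxy)phenoxy]-3-[4-(triisopropylsilyloxy)phenyl]propanal; 13 (E)-3,3',4',5-tetrakis(tert-butyldimethylsilyloxy)stilbene
Product: 15 (2R,3R,4R)-4-{2,4-bis(tert-butyldimethylsilyloxy)-6-[(E)-2-[3,4-bis(tert-butyldimethylsilyloxy)phenyl]ethenyl]phenyl}-3-(methoxymethoxy)-7-(triisopropylsilyloxy)-2-[4-(triisopropylsilyloxy)phenyl]chroman, via 4-hydroxyflavan 14 (not isolated)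
Conditions: 13 (2.5 equiv), BF3·OEt2 (1.5 equiv), CH2Cl2, −78 °C to −10 °C; NaHCO3 quench
Reagents that add atoms: none
Why: BF3 activates the aldehyde of 11 and ring A attacks it through the carbon para to the silyloxy group and ortho to the ether oxygen, a 6-exo-trig intramolecular Friedel–Crafts hydroxyalkylation that closes the pyran ring (C4–C4a) and gives the flavan-3,4-diol derivative 14 as its boron alkoxide. On warming, the C4–O bond of 14 ionises to the benzylic cation stabilised by O-1 and O-7, and ring D of 13 adds through its C-2 in an intermolecular Friedel–Crafts alkylation. The closest known reactions are the Lewis-acid cyclisation of aryl-tethered aldehydes to benzylic alcohols, the acid-mediated coupling of flavan-3,4-diols or their 4-ethers with phenolic nucleophiles, and the one-pot double arylation of aldehydes to unsymmetrical triarylmethanes. C4 is the only new stereocentre and is set by substrate control: in the half-chair cation the 2-aryl group is pseudo-equatorial and the 3-OMOM group pseudo-axial, so the arene should enter axially on the face anti to the C3 oxygen and give the 3,4-trans (4R) product, as in the 2,3-cis (epicatechin-type) series. The step needs regioselectivity on ring A (para direction by the 7-silyloxy group, TIPS shielding of the carbon between the two oxygens), site selectivity on the stilbene (C-2 is para to one silyloxy group, whereas C-4 lies between two OTBS groups, and the alkene and ring E are weaker nucleophiles) and suppression of self-alkylation (excess 13, low temperature).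

Step 9
Reactants: 15 (2R,3R,4R)-4-{2,4-bis(tert-butyldimethylsilyloxy)-6-[(E)-2-[3,4-bis(tert-butyldimethylsilyloxy)phenyl]ethenyl]phenyl}-3-(methoxymethoxy)-7-(triisopropylsilyloxy)-2-[4-(triisopropylsilyloxy)phenyl]chroman
Product: 16 (2R,3R,4R)-4-{2,4-bis(tert-butyldimethylsilyloxy)-6-[(E)-2-[3,4-bis(tert-butyldimethylsilyloxy)phenyl]ethenyl]phenyl}-7-(triisopropylsilyloxy)-2-[4-(triisopropylsilyloxy)phenyl]chroman-3-ol
Conditions: ZnBr2, n-PrSH, CH2Cl2, 0 °C, short reaction time
Reagents that add atoms: none
Why: Lewis acid/thiol cleavage of the MOM acetal (ZnBr2 activates the acetal, the thiol traps the methoxymethyl cation) should leave the aryl silyl ethers, the stilbene and the C4–aryl bond untouched under these short, cold conditions.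

Step 10
Reactants: 16 (2R,3R,4R)-4-{2,4-bis(tert-butyldimethylsilyloxy)-6-[(E)-2-[3,4-bis(tert-butyldimethylsilyloxy)phenyl]ethenyl]phenyl}-7-(triisopropylsilyloxy)-2-[4-(triisopropylsilyloxy)phenyl]chroman-3-ol
Product: 17 (2R,3R,4R)-4-{2-[(E)-2-(3,4-dihydroxyphenyl)ethenyl]-4,6-dihydroxyphenyl}-2-(4-hydroxyphenyl)chroman-3,7-diol
Conditions: TBAF (8 equiv), AcOH (8 equiv), THF, 0 °C to rt, under Ar
Reagents that add atoms: none
Why: Fluoride cleavage of the six aryl silyl ethers, buffered with AcOH so that each phenoxide is protonated at once, should prevent base-induced ring opening at C2 and air oxidation of the catechol, and touches no stereocentre or the E alkene.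

**Compound list**

1 | 4-hydroxybenzaldehyde | O=Cc1ccc(O)cc1 | starting material
2 | 4-(triisopropylsilyloxy)benzaldehyde | O=Cc1ccc(O[Si](C(C)C)(C(C)C)C(C)C)cc1 | intermediate
3 | allyl alcohol | C=CCO | starting material
4 | allyl methoxymethyl ether | C=CCOCOC | intermediate
5 | (Z)-3-(methoxymethoxy)allyllithium | [Li]C/C=C\OCOC | intermediate
6 | [(Z)-3-(methoxymethoxy)allyl]diisopinocampheylborane (isopinocampheyl groups of the (+)-α-pinene series) | COCO/C=C\CB([C@@H]1C[C@@H]2C[C@H]([C@H]1C)C2(C)C)[C@@H]1C[C@@H]2C[C@H]([C@H]1C)C2(C)C | intermediate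
7 | (1R,2R)-2-(methoxymethoxy)-1-[4-(triisopropylsilyloxy)phenyl]but-3-en-1-ol | C=C[C@@H](OCOC)[C@H](O)c1ccc(O[Si](C(C)C)(C(C)C)C(C)C)cc1 | intermediate
8 | 3-iodophenol | Oc1cccc(I)c1 | starting material
9 | (3-iodophenoxy)triisopropylsilane | CC(C)[Si](Oc1cccc(I)c1)(C(C)C)C(C)C | intermediate
10 | triisopropyl[3-({(1R,2R)-2-(methoxymethoxy)-1-[4-(triisopropylsilyloxy)phenyl]but-3-en-1-yl}oxy)phenoxy]silane | C=C[C@@H](OCOC)[C@H](Oc1cccc(O[Si](C(C)C)(C(C)C)C(C)C)c1)c1ccc(O[Si](C(C)C)(C(C)C)C(C)C)cc1 | intermediate
11 | (2S,3R)-2-(methoxymethoxy)-3-[3-(triisopropylsilyloxy)phenoxy]-3-[4-(triisopropylsilyloxy)phenyl]propanal | O=C[C@@H](OCOC)[C@H](Oc1cccc(O[Si](C(C)C)(C(C)C)C(C)C)c1)c1ccc(O[Si](C(C)C)(C(C)C)C(C)C)cc1 | intermediate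
12 | (E)-piceatannol, (E)-3,3',4',5-tetrahydroxystilbene | Oc1cc(O)cc(/C=C/c2ccc(O)c(O)c2)c1 | starting material
13 | (E)-3,3',4',5-tetrakis(tert-butyldimethylsilyloxy)stilbene | CC(C)(C)[Si](C)(C)Oc1cc(O[Si](C)(C)C(C)(C)C)cc(/C=C/c2ccc(O[Si](C)(C)C(C)(C)C)c(O[Si](C)(C)C(C)(C)C)c2)c1 | intermediate
14 | (2R,3R)-3-(methoxymethoxy)-7-(triisopropylsilyloxy)-2-[4-(triisopropylsilyloxy)phenyl]chroman-4-ol, both C4 epimers | CC(C)[Si](C(C)C)(C(C)C)Oc1ccc([C@H]2Oc3cc(O[Si](C(C)C)(C(C)C)C(C)C)ccc3C(O)[C@H]2OCOC)cc1 | intermediate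
15 | (2R,3R,4R)-4-{2,4-bis(tert-butyldimethylsilyloxy)-6-[(E)-2-[3,4-bis(tert-butyldimethylsilyloxy)phenyl]ethenyl]phenyl}-3-(methoxymethoxy)-7-(triisopropylsilyloxy)-2-[4-(triisopropylsilyloxy)phenyl]chroman | CC(C)[Si](C(C)C)(C(C)C)Oc1ccc([C@H]2Oc3cc(O[Si](C(C)C)(C(C)C)C(C)C)ccc3[C@H](c3c(O[Si](C)(C)C(C)(C)C)cc(O[Si](C)(C)C(C)(C)C)cc3/C=C/c3ccc(O[Si](C)(C)C(C)(C)C)c(O[Si](C)(C)C(C)(C)C)c3)[C@H]2OCOC)cc1 | intermediate
16 | (2R,3R,4R)-4-{2,4-bis(tert-butyldimethylsilyloxy)-6-[(E)-2-[3,4-bis(tert-butyldimethylsilyloxy)phenyl]ethenyl]phenyl}-7-(triisopropylsilyloxy)-2-[4-(triisopropylsilyloxy)phenyl]chroman-3-ol | CC(C)[Si](C(C)C)(C(C)C)Oc1ccc([C@H]2Oc3cc(O[Si](C(C)C)(C(C)C)C(C)C)ccc3[C@H](c3c(O[Si](C)(C)C(C)(C)C)cc(O[Si](C)(C)C(C)(C)C)cc3/C=C/c3ccc(O[Si](C)(C)C(C)(C)C)c(O[Si](C)(C)C(C)(C)C)c3)[C@H]2O)cc1 | intermediate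
17 | (2R,3R,4R)-4-{2-[(E)-2-(3,4-dihydroxyphenyl)ethenyl]-4,6-dihydroxyphenyl}-2-(4-hydroxyphenyl)chroman-3,7-diol | Oc1ccc([C@H]2Oc3cc(O)ccc3[C@H](c3c(O)cc(O)cc3/C=C/c3ccc(O)c(O)c3)[C@H]2O)cc1 | target

**Step count and risks**

Total steps: 10. Longest linear sequence: 7 (steps 1, 3, 5, 6, 8, 9, 10).

Steps most likely to fail:

Step 8. With a stoichiometric Lewis acid the C4 cation may be consumed by alkylation of ring A of a second molecule, the stilbene may be attacked at a site other than C-2 of ring D, or the MOM ether may ionise before the coupling is over. The fallback separates ring closure from coupling and uses the established two-stage activation of 4-oxygenated flavans. It sets out from 11: cyclisation alone (BF3·OEt2, CH2Cl2, −78 °C, cold quench with Et3N and NaHCO3) and isolation of the 4-hydroxyflavan 14; acetylation (Ac2O, DMAP, pyridine) to (2R,3S)-4-acetoxy-3-(methoxymethoxy)-7-(triisopropylsilyloxy)-2-[4-(triisopropylsilyloxy)phenyl]chroman F1; then coupling of F1 with excess 13 under catalytic TMSOTf at −78 °C, where the cation forms only in the presence of the nucleophile. It comes back to the route at 15.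

Step 5. The hindered secondary alkoxide may couple slowly, so that oxidation of the alcohol to the ketone or transfer of a silyl group from an aryl silyl ether to the alkoxide at 100 °C takes over. The fallback is a metal-free arylation at room temperature by ligand coupling at hypervalent iodine. It sets out from 9 and 7: one-pot oxidation of 9 (mCPBA, TsOH·H2O, then 1,3,5-trimethoxybenzene) gives [3-(triisopropylsilyloxy)phenyl](2,4,6-trimethoxyphenyl)iodonium 4-methylbenzenesulfonate F2; the sodium alkoxide of 7 (NaH, tert-butyl methyl ether, rt) then attacks iodine and the less electron-rich aryl group is transferred to oxygen, again with retention at carbon. It comes back at 10.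

Step 6. The free aldehyde may lose aryloxide by β-elimination or epimerise at its α-carbon during isolation. The fallback avoids the free aldehyde and sets out from 10: ozonolysis in CH2Cl2–MeOH at −78 °C to the indicator end point, Me2S, then HC(OMe)3 and pyridinium p-toluenesulfonate in the same flask give (2S,3R)-1,1-dimethoxy-2-(methoxymethoxy)-3-[3-(triisopropylsilyloxy)phenoxy]-3-[4-(triisopropylsilyloxy)phenyl]propane F3, which is stable to base and storage. Under the conditions of step 8, BF3 ionises the acetal, ring A closes to the 4-methoxyflavan (2R,3R)-4-methoxy-3-(methoxymethoxy)-7-(triisopropylsilyloxy)-2-[4-(triisopropylsilyloxy)phenyl]chroman F4 (not isolated), and F4 ionises and couples with 13 as before. It comes back at 15.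

**Further compounds**

F1 | step 8 | (2R,3S)-4-acetoxy-3-(methoxymethoxy)-7-(triisopropylsilyloxy)-2-[4-(triisopropylsilyloxy)phenyl]chroman, both C4 epimers | CC(C)[Si](C(C)C)(C(C)C)Oc1ccc([C@H]2Oc3cc(O[Si](C(C)C)(C(C)C)C(C)C)ccc3C(OC(C)=O)[C@H]2OCOC)cc1
F2 | step 5 | [3-(triisopropylsilyloxy)phenyl](2,4,6-trimethoxyphenyl)iodonium 4-methylbenzenesulfonate | COc1cc(OC)c([I+]c2cccc(O[Si](C(C)C)(C(C)C)C(C)C)c2)c(OC)c1.Cc1ccc(S(=O)(=O)[O-])cc1
F3 | step 6 | (2S,3R)-1,1-dimethoxy-2-(methoxymethoxy)-3-[3-(triisopropylsilyloxy)phenoxy]-3-[4-(triisopropylsilyloxy)phenyl]propane | COC(OC)[C@@H](OCOC)[C@H](Oc1cccc(O[Si](C(C)C)(C(C)C)C(C)C)c1)c1ccc(O[Si](C(C)C)(C(C)C)C(C)C)cc1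
F4 | step 6 | (2R,3R)-4-methoxy-3-(methoxymethoxy)-7-(triisopropylsilyloxy)-2-[4-(triisopropylsilyloxy)phenyl]chroman, both C4 epimers | CC(C)[Si](C(C)C)(C(C)C)Oc1ccc([C@H]2Oc3cc(O[Si](C(C)C)(C(C)C)C(C)C)ccc3C(OC)[C@H]2OCOC)cc1
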